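**Assumption:** the target (5‑hydroxy‑3,7‑dimethoxy‑4'‑prenyloxyflavone) has no stereocentre and no stereogenic double bond, so it is achiral and "single enantiomer" requires no stereocontrol.

**Retrosynthetic overview**
1. Target 11 ⇒ kumatakenin 10 by a last‑step chemoselective 4'‑O‑prenylation; the 5‑OH is chelated to C4=O and stays free.
2. 10 ⇒ bis‑benzyl ether 9 (one hydrogenolysis frees 5‑OH and 4'‑OH) ⇒ flavonol 8 (3‑O‑methylation).
3. 8 ⇒ 2'‑hydroxychalcone 6 by oxidative cyclisation; the pyranone C ring is the only ring formed, rings A and B are bought.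
4. 6 ⇒ acetophenone 3 + aldehyde 4 by an intermolecular Claisen–Schmidt aldol condensation, the key C–C bond (future C2–C3 unit).
5. 3 ⇒ 2',4',6'‑trihydroxyacetophenone 1 by 4‑O‑methylation, then mono‑O‑benzylation.

**Route**

Step 1
Reactants: 1 1-(2,4,6-trihydroxyphenyl)ethanone (2',4',6'-trihydroxyacetophenone)
Product: 2 1-(2,6-dihydroxy-4-methoxyphenyl)ethanone
Conditions: Me2SO4 (1.0 equiv), K2CO3 (1.0 equiv), acetone, reflux, 4 h; chromatography to remove the dimethyl ether
Reagents that add atoms: dimethyl sulfate COS(=O)(=O)OC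
Why: Williamson etherification goes first at the 4‑OH, the most acidic hydroxyl and the only one not hydrogen‑bonded to the acetyl carbonyl.

Step 2
Reactants: 2 1-(2,6-dihydroxy-4-methoxyphenyl)ethanone
Product: 3 1-[2-(benzyloxy)-6-hydroxy-4-methoxyphenyl]ethanone
Conditions: BnBr (1.05 equiv), K2CO3 (1.1 equiv), acetone, reflux, 6 h
Reagents that add atoms: benzyl bromide BrCc1ccccc1
Why: Williamson mono‑benzylation of two equivalent hydroxyls stops after one alkylation because the remaining OH is locked in the carbonyl chelate and is far less nucleophilic.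

Step 3
Reactants: 3 1-[2-(benzyloxy)-6-hydroxy-4-methoxyphenyl]ethanone; 4 4-(benzyloxy)benzaldehyde
Product: 6 (E)-1-[2-(benzyloxy)-6-hydroxy-4-methoxyphenyl]-3-[4-(benzyloxy)phenyl]prop-2-en-1-one, via racemic β-hydroxy ketone aldol adduct 5 (not isolated)
Conditions: 50% aq KOH (excess), EtOH/THF, rt, 48 h; then cold dilute HCl
Reagents that add atoms: none
Why: Claisen–Schmidt crossed aldol condensation of the methyl ketone enolate with a non‑enolisable aldehyde, followed by E1cB dehydration of the aldol, gives the conjugated (E)‑chalcone and removes the transient carbinol centre.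

Step 4
Reactants: 6 (E)-1-[2-(benzyloxy)-6-hydroxy-4-methoxyphenyl]-3-[4-(benzyloxy)phenyl]prop-2-en-1-one
Product: 8 5-(benzyloxy)-2-[4-(benzyloxy)phenyl]-3-hydroxy-7-methoxy-4H-chromen-4-one, via racemic trans-dihydroflavonol 7 (not isolated)
Conditions: 30% H2O2 (5 equiv), 2 M aq NaOH (5 equiv), MeOH/THF, 0 °C to rt; then dilute HCl
Reagents that add atoms: hydrogen peroxide OO
Why: Algar–Flynn–Oyamada oxidative cyclisation closes the pyranone ring 6‑endo (favoured by the electron‑rich 4‑benzyloxyphenyl ring and low temperature) to the dihydroflavonol, which alkaline peroxide dehydrogenates in situ to the achiral flavonol.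

Step 5
Reactants: 8 5-(benzyloxy)-2-[4-(benzyloxy)phenyl]-3-hydroxy-7-methoxy-4H-chromen-4-one
Product: 9 5-(benzyloxy)-2-[4-(benzyloxy)phenyl]-3,7-dimethoxy-4H-chromen-4-one
Conditions: MeI (3 equiv), K2CO3 (2 equiv), acetone, reflux, 8 h
Reagents that add atoms: iodomethane CI
Why: Williamson O‑methylation of the acidic enolic 3‑OH, the only free hydroxyl in the molecule.

Step 6
Reactants: 9 5-(benzyloxy)-2-[4-(benzyloxy)phenyl]-3,7-dimethoxy-4H-chromen-4-one
Product: 10 5-hydroxy-2-(4-hydroxyphenyl)-3,7-dimethoxy-4H-chromen-4-one (kumatakenin)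
Conditions: H2 (1 atm), 10% Pd/C, THF/MeOH 1:1, rt, 3 h (stop at full conversion)
Reagents that add atoms: none
Why: Catalytic hydrogenolysis cleaves both aryl benzyl ethers (2 equiv toluene) while the methyl ethers and the tetrasubstituted, conjugated C2=C3 bond of the chromone are inert at 1 atm.

Step 7
Reactants: 10 5-hydroxy-2-(4-hydroxyphenyl)-3,7-dimethoxy-4H-chromen-4-one (kumatakenin)
Product: 11 5-hydroxy-3,7-dimethoxy-2-{4-[(3-methylbut-2-en-1-yl)oxy]phenyl}-4H-chromen-4-one (target)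
Conditions: prenyl bromide (1.1 equiv), K2CO3 (1.2 equiv), acetone, reflux, 4 h
Reagents that add atoms: 1-bromo-3-methylbut-2-ene (prenyl bromide) CC(C)=CCBr
Why: Chemoselective Williamson (SN2) O‑alkylation of the acidic, unchelated 4'‑phenol; the 5‑OH is tied up in the hydrogen bond to C4=O and does not react with a slight excess of reagent and mild base.

**Compound list**

1 | 1-(2,4,6-trihydroxyphenyl)ethanone (2',4',6'-trihydroxyacetophenone) | CC(=O)c1c(O)cc(O)cc1O | starting material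
2 | 1-(2,6-dihydroxy-4-methoxyphenyl)ethanone | CC(=O)c1c(O)cc(OC)cc1O | intermediate
3 | 1-[2-(benzyloxy)-6-hydroxy-4-methoxyphenyl]ethanone | CC(=O)c1c(O)cc(OC)cc1OCc1ccccc1 | intermediate
4 | 4-(benzyloxy)benzaldehyde | O=Cc1ccc(OCc2ccccc2)cc1 | starting material
5 | racemic 1-[2-(benzyloxy)-6-hydroxy-4-methoxyphenyl]-3-[4-(benzyloxy)phenyl]-3-hydroxypropan-1-one (aldol adduct, not isolated) | COc1cc(O)c(C(=O)CC(O)c2ccc(OCc3ccccc3)cc2)c(OCc2ccccc2)c1 | intermediate
6 | (E)-1-[2-(benzyloxy)-6-hydroxy-4-methoxyphenyl]-3-[4-(benzyloxy)phenyl]prop-2-en-1-one (chalcone) | COc1cc(O)c(C(=O)/C=C/c2ccc(OCc3ccccc3)cc2)c(OCc2ccccc2)c1 | intermediate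
7 | racemic trans-5-(benzyloxy)-2-[4-(benzyloxy)phenyl]-3-hydroxy-7-methoxychroman-4-one (dihydroflavonol, not isolated; (2R,3R) enantiomer drawn) | COc1cc(OCc2ccccc2)c2c(c1)O[C@H](c1ccc(OCc3ccccc3)cc1)[C@@H](O)C2=O | intermediate
8 | 5-(benzyloxy)-2-[4-(benzyloxy)phenyl]-3-hydroxy-7-methoxy-4H-chromen-4-one | COc1cc(OCc2ccccc2)c2c(=O)c(O)c(-c3ccc(OCc4ccccc4)cc3)oc2c1 | intermediate
9 | 5-(benzyloxy)-2-[4-(benzyloxy)phenyl]-3,7-dimethoxy-4H-chromen-4-one | COc1cc(OCc2ccccc2)c2c(=O)c(OC)c(-c3ccc(OCc4ccccc4)cc3)oc2c1 | intermediate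
10 | 5-hydroxy-2-(4-hydroxyphenyl)-3,7-dimethoxy-4H-chromen-4-one (kumatakenin) | COc1cc(O)c2c(=O)c(OC)c(-c3ccc(O)cc3)oc2c1 | intermediate
11 | 5-hydroxy-3,7-dimethoxy-2-{4-[(3-methylbut-2-en-1-yl)oxy]phenyl}-4H-chromen-4-one | COc1cc(O)c2c(=O)c(OC)c(-c3ccc(OCC=C(C)C)cc3)oc2c1 | target

**Step count and risks**

Total steps: 7. Longest linear sequence: 7 steps (1 → 11); aldehyde 4 enters convergently at step 3.

Steps most likely to fail:

Step 1 (mono‑methylation may over‑ or under‑alkylate). The fallback sets out from 1 and returns at 2. Compound 1 is exhaustively methylated (excess Me2SO4, K2CO3, acetone, reflux) to 1-(2,4,6-trimethoxyphenyl)ethanone F1. BBr3 (2.2 equiv, CH2Cl2, −78 to 0 °C) then removes only the two methyl ethers ortho to the acetyl group under carbonyl‑chelation control; the 4‑OMe is the least basic ether oxygen and survives, giving 2. This replaces a statistical alkylation with exhaustive alkylation plus directed dealkylation.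

Step 3 (the doubly ortho‑substituted, phenoxide‑bearing ketone may condense sluggishly with the electron‑rich aldehyde). The fallback sets out from 3 and returns at 6. The chelated phenol of 3 is capped (NaH, MOMCl, DMF, 0 °C) to give 1-[2-(benzyloxy)-4-methoxy-6-(methoxymethoxy)phenyl]ethanone F2. This non‑phenolic ketone undergoes the same Claisen–Schmidt condensation with 4 (KOH, EtOH, rt) through the racemic aldol adduct 1-[2-(benzyloxy)-4-methoxy-6-(methoxymethoxy)phenyl]-3-[4-(benzyloxy)phenyl]-3-hydroxypropan-1-one F3, which is not isolated, to the MOM chalcone (E)-1-[2-(benzyloxy)-4-methoxy-6-(methoxymethoxy)phenyl]-3-[4-(benzyloxy)phenyl]prop-2-en-1-one F4. Brief HCl in MeOH/THF at rt removes the MOM group and returns 6. Any flavanone formed on deprotection reopens to the chalcone under the alkaline conditions of step 4.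

Step 4 (6'‑alkoxy chalcones can divert to aurones by 5‑exo closure). The fallback sets out from 6 and returns at 8. Catalytic I2 in DMSO at 120 °C cyclodehydrogenates 6 to the flavone 5-(benzyloxy)-2-[4-(benzyloxy)phenyl]-7-methoxy-4H-chromen-4-one F5. Dimethyldioxirane (acetone/CH2Cl2, 0 °C) epoxidises its C2=C3 bond to racemic 5-(benzyloxy)-2-[4-(benzyloxy)phenyl]-2,3-epoxy-7-methoxy-2,3-dihydro-4H-chromen-4-one F6 (ring fusion necessarily cis). Catalytic p‑TsOH in CH2Cl2 opens and tautomerises the epoxide to flavonol 8. This separates ring closure from C3 oxygenation, so no aurone can form.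

**Further compounds**

F1 | step 1 | 1-(2,4,6-trimethoxyphenyl)ethanone | CC(=O)c1c(OC)cc(OC)cc1OC
F2 | step 3 | 1-[2-(benzyloxy)-4-methoxy-6-(methoxymethoxy)phenyl]ethanone | CC(=O)c1c(OCOC)cc(OC)cc1OCc1ccccc1
F3 | step 3 | racemic 1-[2-(benzyloxy)-4-methoxy-6-(methoxymethoxy)phenyl]-3-[4-(benzyloxy)phenyl]-3-hydroxypropan-1-one | COCOc1cc(OC)cc(OCc2ccccc2)c1C(=O)CC(O)c1ccc(OCc2ccccc2)cc1
F4 | step 3 | (E)-1-[2-(benzyloxy)-4-methoxy-6-(methoxymethoxy)phenyl]-3-[4-(benzyloxy)phenyl]prop-2-en-1-one | COCOc1cc(OC)cc(OCc2ccccc2)c1C(=O)/C=C/c1ccc(OCc2ccccc2)cc1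
F5 | step 4 | 5-(benzyloxy)-2-[4-(benzyloxy)phenyl]-7-methoxy-4H-chromen-4-one | COc1cc(OCc2ccccc2)c2c(=O)cc(-c3ccc(OCc4ccccc4)cc3)oc2c1
F6 | step 4 | racemic 5-(benzyloxy)-2-[4-(benzyloxy)phenyl]-2,3-epoxy-7-methoxy-2,3-dihydro-4H-chromen-4-one | COc1cc(OCc2ccccc2)c2c(c1)OC1(c3ccc(OCc4ccccc4)cc3)OC1C2=O
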